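The violet and red runs are my starting point, and the flask has to be read from them.

all flasks: gas phase 2.2 mM (held)

|  | substrate | remark | time |
|---|---|---|---|
| violet | 0.070 M | run made earlier |  |
| red | 0.11 M | run made earlier |  |
| flask | 0.050 M |  | 6.0 min |

| run | time / min | target / % |
|---|---|---|
| violet | 0.500 | 3.2 |
| violet | 0.833 | 6.7 |
| violet | 1.50 | 7.8 |
| violet | 3.00 | 15.8 |
| violet | 6.00 | 21.7 |
| red | 0.500 | 3.2 |
| red | 1.50 | 4.8 |
| red | 3.00 | 7.3 |
| red | 4.00 | 11.4 |
| red | 6.00 | 14.3 |

(readings scatter by 1 percentage point)

- at the start none of the gas phase is in solution

1. target at 6.0 min, in percent of the substrate charged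
2. the change that raises the amount of target at 6.0 min, in percent of the substrate charged most ("none" if none brings more than 2 percentage points) (Tuesday's / Saturday's / none)
3. amount of target at 6.0 min, in percent of the substrate charged, after Saturday's

- Tuesday's: doubling the transfer coefficient of the gas phase, all else as stated
- Saturday's: doubling the saturation concentration of gas phase, all else as stated

Before reckoning, I ask which given number has to be known well. The flask's time and substrate charge are stated, and its saturation concentration equals that of both runs, so none of these needs estimating. The number that matters is how much target the gas supply yields. Violet holds 15.2 mM of target at 6.00 min and red 15.7 mM, although their substrate charges are 0.070 M and 0.11 M. To within the readings, that is zero order in substrate.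

I therefore carry one quantity, the gas budget, defined as the millimoles per litre of target formed per minute, averaged over both runs to 6.00 min: 2.58 mM min⁻¹. One point of scatter on the last red reading is 1.10 mM, and because the budget averages the two runs, that would move my answer for the flask by 1.1 percentage points.

My reckoning is the budget times the time, divided by the charge, which gives 30.9 %. Saturday's doubles the saturation concentration, which more than doubles its gap to any dissolved gas present, while Tuesday's doubles the coefficient on the same gap. I choose Saturday's, and a doubled budget gives 61.8 %.

The forecast says 29.5 % (25 % to 33 %), also Saturday's, and 55 % (45 % to 63 %) after Saturday's, lower than my figure. Its ground: "Product formed is therefore essentially independent of substrate".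

The flask gives 28.1 %, and the best change is Saturday's, with 42.7 %, below the forecast's low end.

    gas phase ⇌ dissolved gas, rate k1*(csat - [dissolved gas]) (kL = 0.0410 s⁻¹)
    substrate + dissolved gas → target (k = 5.90 L mol⁻¹ s⁻¹)
    substrate → side product A (k = 0.00190 s⁻¹)
    substrate + target → side product B (k = 0.0850 L mol⁻¹ s⁻¹)
    substrate ⇌ dormant form (K = 11.0, k = 0.00450 s⁻¹)

The budget gives 20.6 % for the neighbour flask read at 4.0 min, which holds 24.0 %. Saturday's flask forms target at 3.56 mM min⁻¹ on average over its 6.0 min, less than the doubled 5.16 mM min⁻¹. In the flask, the half-life of substrate by the forward step to dormant form, 2.6 min, is shorter than the 6.0 min run. At 6.00 min that forward step uses substrate at 0.41 times the rate of the step to target, and the flask holds 41.6 % dormant form beside 1.95 % substrate.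

Readings and results come from a simulation from invented constants, and the scatter is random.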